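All compound numbers refer to the compound list after the steps. The heterocyclic core is numbered in the isoflavonoid way throughout (given in the first section).

## Analysis of the target

Target 19 is a coumestan (6H-benzofuro[3,2-c]chromen-6-one). Ring A (benzo ring of the coumarin), lactone ring B, furan ring C and benzo ring D form one flat conjugated tetracycle, and ring E, a 2,2-dimethyl-3,4-dihydro-2H-pyran, is fused to ring A. Numbering: O1, C2 (lactone carbonyl), C3, C4, C4a, C5 to C8 and C8a in rings A and B, and C1' to C6' in ring D. The ring-E oxygen sits on C5 and its CH2 on C6, the methoxy group is on C7, the only ring-A hydrogen is on C8, the furan oxygen bridges C4 and C2', and the phenol is on C4'. There is no stereocenter, so every stereocenter that appears on the way is transient and is handled as a racemate. Sensitive sites are the lactone (opened by hydroxide or alkoxide), the free phenol, the electron-rich ring A and the benzylic CH2 of ring E, which can lose hydride to quinone oxidants. The difficulty is regiochemical: ring A is pentasubstituted with three different oxygen functions in a fixed order, and ring D must sit on C3 with its ortho oxygen on C4, not the reverse. The strategy rests on C3, which carries ring D and lies between C4 (bonded to ring A) and C2 (bonded to O1). This C4a–C4–C3(aryl)–C2–O1 array is that of an isoflavone, and an isoflavone arises from a 2'-hydroxychalcone when the aryl group moves from the β- to the α-carbon.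

## Retrosynthetic reasoning

19 from 18. The O–acetyl bond at C4' is cut. The phenol has to be masked during the preceding oxidation, because a free hydroxyl para to C3 would open a quinone-methide pathway. The forward step must cleave an aryl ester without opening the lactone, which points to acid-catalysed transesterification.

18 from 15. No skeletal bond is cut; the oxidation level is lowered. The C2 carbonyl goes back to an OCH2 group and the C3=C4 bond of the benzofuran to a CH–CH unit, which gives the cis-pterocarpan acetate 15 with all five rings in place. The forward reaction is three successive two-electron oxidations through 16 and 17, each at a C–H bond α to oxygen. It must leave the CH2 of ring E alone.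

15 from 14. The acetate is removed to give the free phenol 14.

14 from 11. The bond between the C2' oxygen and C4 is cut, C4 goes back to a carbonyl and C2–C3 to the enol-ether double bond. This is the right place because the C4 carbonyl of isoflavone 11 sits exactly where the furan oxygen must attach, with the ortho hydroxyl of ring D positioned to close a five-membered ring. The forward reaction is hydride reduction through 12 and 13, then acid ionisation of the C4 carbinol and capture by the C2' hydroxyl. No carbon–carbon bond is made.

11 from 10. Both O-benzyl bonds are cut. Benzyl ethers survive the base of the aldol step, the thallium oxidant and hot dilute acid, and leave together on hydrogenolysis. The ortho ether must stay on during the acid ring closure that makes 10 (see step 4).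

10 from 8. This is the key disconnection. The C3–C1' bond and the O1–C2 bond are cut and ring D is returned to the neighbouring carbon, the β-carbon of chalcone 8. Cutting here turns the 3-aryl unit into an enone that is one condensation away from two simple pieces. A direct C3–aryl bond formation would instead need a halogenated chromone and an arylmetal. The forward reaction must move ring D by one carbon, leave the old β-carbon at the aldehyde oxidation level (acetal 9) and close the pyranone on the ring-A hydroxyl.

8 from 5 and 6. The Cα=Cβ double bond is cut into methyl ketone 5 and aldehyde 6, which cannot enolise. The forward reaction is a base-mediated aldol condensation.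

5 from 4, and 4 from 1 and 2. Ring E is cut at the bond from ring A to the former aldehyde carbon of 2 and at the O–CMe2 bond, after the ring alkene has been put back. Ketone 1 is symmetric: its two hydroxyls and its two free ring positions are equivalent, so only one chromene can form and the ring-A pattern of 19 is fixed in the first step. The alkene of 4 is saturated before the oxidant of step 4 is used.

## Alternatives that were turned down

Alternative 1: Furan ring C is cut at C3–C1' and O–C2', and ring D is built as a carbocycle that is aromatised last.
- Forward key step: the 4-hydroxycoumarin A2 (7-methoxy, ring E on C5–C6) is alkylated at C3 by 6-bromo-3-ethoxycyclohex-2-en-1-one A3 with K2CO3. TsOH in the same flask then condenses the C4 hydroxyl with the ketone and hydrolyses the enol ether, giving cyclohexanone A1.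
- For it: A2 should be reachable from ketone 5 in one carbonate acylation, the lactone has the right oxidation level from the start, and the route needs about five steps against nine. On step economy and convergence it is the stronger plan.
- Against it: C3 of A2 is part of an ambident enolate, and A3 is a secondary α-bromo ketone that can lose HBr and aromatise instead of being substituted. The C4 hydroxyl is peri to the ring-E oxygen. The last step must dehydrogenate a cyclohexanone to a phenol with the benzylic CH2 of ring E present, so the uncertain chemistry sits in the last two steps.
- Comparison: the chosen strategy is longer, but brings ring D in as an aromatic ring with both oxygens already placed, uses steps with close counterparts in isoflavonoid chemistry, and has its one uncertain step early, on cheap material.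

Alternative 2: Ring B is cut at C4–C4a and O1–C2.
- Forward key step: phloroglucinol A5 and ethyl 6-benzyloxy-2-oxo-2,3-dihydrobenzofuran-3-carboxylate A6 are heated in diphenyl ether. One carbonyl acylates the arene, the other esterifies the neighbouring hydroxyl, the five-membered lactone opens and the 3-aryl-4-hydroxycoumarin A4 forms.
- For it: the lactone and the C3–aryl bond arrive at the correct oxidation level, and furan ring C then needs only loss of water between the C4 and C2' hydroxyls. On assembling rings B, C and D without late oxidation it is stronger than the chosen route.
- Against it: A4 has four free hydroxyls and two equally activated free positions on ring A (C6 and C8). Methylating only O7 and building ring E on O5 and C6 asks for a selectivity the structure does not supply: the C4 enol is the most acidic hydroxyl, and C8 is as nucleophilic as C6.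
- Comparison: the whole difficulty moves to differentiating ring A, where the chosen route settles that pattern in step 1 through the symmetry of 1.

Alternative 3: Rings B and C are cut at O–C4, C3–C2 and C2–O1.
- Forward key step: the diarylalkyne A8 is treated with PdI2 (divalent palladium), thiourea, CO, Cs2CO3 and CBr4. The ring-D phenol adds to the alkyne carbon on ring A, CO inserts into the vinylpalladium bond and the ring-A phenol traps the acylpalladium, giving benzyl ether A7, one hydrogenolysis away from 19.
- For it: two rings and the carbonyl form in one catalytic operation at the final oxidation level, with the shortest endgame of all the plans and no thallium. On convergence it is clearly stronger.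
- Against it: A8 needs an alkyne on the ring-A carbon flanked by two oxygens, which means a regioselective halogenation of a very electron-rich chroman and a hindered coupling. Both aryl groups of A8 carry an ortho hydroxyl, so either can add to the alkyne first. If the ring-A phenol adds, the isomeric lactone with rings A and D exchanged results, and nothing in A8 clearly biases the choice.
- Comparison: in the chosen strategy the connectivity of isoflavone 10 decides which ring becomes the benzofuran and which the coumarin (ring D on C3, ring A on the C4 carbonyl), not a small difference in phenol reactivity.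

Key step: step 4

Assumption: 1, 2 and 6 are taken as purchased materials; the target is achiral, so every chiral intermediate is carried as a racemate.

## Route

Step 1
Reactants: 1 2,6-dihydroxy-4-methoxyacetophenone; 2 3-methylbut-2-enal (prenal)
Product: 4 1-(7-hydroxy-5-methoxy-2,2-dimethyl-2H-chromen-8-yl)ethanone, via ortho-quinone methide 3 (not isolated)
Conditions: 2 (1.5 equiv), pyridine, 120 °C, sealed tube
Reagents that add atoms: none
Why: Pyridine-mediated chromenylation of a resorcinol-type phenol: the ring carbon between a hydroxyl and the methoxy group adds to the aldehyde, loss of water gives ortho-quinone methide 3, and oxa-6π electrocyclisation closes the 2H-pyran. The two hydroxyls and the two free ring positions of 1 are equivalent, so one regioisomer should form, and the remaining hydroxyl is hydrogen-bonded to the ketone, which should slow a second annulation.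

Step 2
Reactants: 4 1-(7-hydroxy-5-methoxy-2,2-dimethyl-2H-chromen-8-yl)ethanone
Product: 5 1-(7-hydroxy-5-methoxy-2,2-dimethylchroman-8-yl)ethanone
Conditions: H2 (1 atm), 10% Pd/C, EtOAc, rt
Reagents that add atoms: none
Why: Heterogeneous hydrogenation of the styrene-type ring alkene; the hydrogen-bonded aryl ketone and the aryl ethers should be inert at 1 atm and rt. The alkene is removed here because it would be oxythallated in step 4.

Step 3
Reactants: 5 1-(7-hydroxy-5-methoxy-2,2-dimethylchroman-8-yl)ethanone; 6 2,4-bis(benzyloxy)benzaldehyde
Product: 8 (E)-3-[2,4-bis(benzyloxy)phenyl]-1-(7-hydroxy-5-methoxy-2,2-dimethylchroman-8-yl)prop-2-en-1-one (the 2'-hydroxychalcone), via aldol adduct 7 (not isolated)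
Conditions: KOH (excess), EtOH–THF–H2O, rt; then 1 M HCl, 0 °C
Reagents that add atoms: none
Why: Claisen–Schmidt condensation: the enolate of methyl ketone 5 adds to the non-enolisable aldehyde 6, and β-elimination from aldol 7 gives the conjugated (E)-enone. In base the ortho hydroxyl is a phenoxide conjugated with the carbonyl, which should disfavour oxa-Michael closure to the flavanone, and cold acidification returns the chelated phenol.

Step 4
Reactants: 8 (E)-3-[2,4-bis(benzyloxy)phenyl]-1-(7-hydroxy-5-methoxy-2,2-dimethylchroman-8-yl)prop-2-en-1-one
Product: 10 3-[2,4-bis(benzyloxy)phenyl]-7-methoxy-4H-chromen-4-one bearing ring E fused at C5–C6 with its oxygen on C5 (the isoflavone), via dimethyl acetal 9 (not isolated)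
Conditions: Tl(NO3)3·3H2O (1.1 equiv), MeOH–HC(OMe)3, rt; then 10% aq HCl, 50 °C to reflux
Reagents that add atoms: none
Why: Tl(NO3)3 (trivalent thallium) adds to the enone C=C with the metal on the α-carbon and methanol on the β-carbon, which is benzylic to the electron-rich ring D. Heterolysis of the weak C–Tl bond, with release of TlNO3 (univalent thallium), is assisted by ring D through a bridged phenonium ion, so the aryl group ends on the α-carbon (the new C3–C1' bond) and the β-carbon becomes an oxocarbenium ion that methanol traps as dimethyl acetal 9; HC(OMe)3 takes up the water of the hydrated salt so that methanol is the nucleophile. Aqueous HCl then ionises the acetal, the ring-A hydroxyl adds to the oxocarbenium carbon in a 6-exo-trig closure (O1–C2), and loss of methanol from the 2-methoxyisoflavanone gives the pyranone. This is the known Tl(NO3)3 oxidative rearrangement of 2'-hydroxychalcones to isoflavones, related to the 1,2-aryl shift of aryl ketones to arylacetates with the same salt. The stereocenter at C3 of 9 is racemic and disappears on elimination, so no stereocontrol is needed. Aryl migration must be faster than attack of the phenol on the β-carbon (aurone or flavanone formation) and faster than oxidation of ring A: the ortho- and para-benzyloxy groups give ring D a high migratory aptitude, the hydroxyl is held in a hydrogen bond to the carbonyl, and the acyl group lowers the electron density of ring A. Both ring-D oxygens stay benzylated through the acid treatment, because a free ortho hydroxyl on the migrated ring would close a five-membered ring on the same acetal carbon.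

Step 5
Reactants: 10 the bis(benzyloxy)isoflavone
Product: 11 3-(2,4-dihydroxyphenyl)-7-methoxy-4H-chromen-4-one bearing ring E fused at C5–C6 with its oxygen on C5
Conditions: H2 (1 atm), 10% Pd/C, EtOAc–MeOH, rt, stopped after uptake of 2 equiv
Reagents that add atoms: none
Why: Hydrogenolysis of the two benzyl aryl ethers on palladium, which should be faster than saturation of the C2=C3 bond of the vinylogous ester. Any C2–C3 saturated material that forms is compound 12, an intermediate of step 6, so it is not lost.

Step 6
Reactants: 11 the 2',4'-dihydroxyisoflavone
Product: 14 racemic cis-pterocarpan (6a,11a-dihydro-6H-benzofuro[3,2-c]chromene skeleton: C2' oxygen bonded to C4; H-3 and H-4 cis; 4'-hydroxy; 7-methoxy; ring E on C5–C6), via isoflavanone 12 (not isolated), via isoflavan-4-ol 13 (not isolated)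
Conditions: NaBH4 (excess), THF–EtOH, 0 °C to rt; then 3 M aq HCl to pH 1, rt
Reagents that add atoms: none
Why: Known borohydride conversion of 2'-hydroxyisoflavones to pterocarpans: conjugate reduction gives isoflavanone 12, carbonyl reduction gives isoflavan-4-ol 13, and acid ionises the C4 carbinol to a benzylic cation stabilised by the three oxygens of ring A, which the C2' hydroxyl captures in a 5-exo closure. Only the cis fusion of the five- and six-membered rings is free of strain; both new stereocenters are racemic and are removed in step 8.

Step 7
Reactants: 14 the cis-pterocarpan phenol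
Product: 15 4'-O-acetate of the cis-pterocarpan (racemic)
Conditions: Ac2O, pyridine, DMAP (cat.), CH2Cl2, rt
Reagents that add atoms: acetic anhydride, CC(=O)OC(C)=O
Why: Standard acylation of a phenol by nucleophilic catalysis. The acetate lowers the electron density of ring D and blocks quinone-methide formation in the oxidation that follows.

Step 8
Reactants: 15 the cis-pterocarpan acetate
Product: 18 coumestan acetate (4'-O-acetate of the target), via pterocarpene acetate 16 (not isolated), via lactol 17 (not isolated)
Conditions: DDQ (3.3 equiv), 1,4-dioxane–H2O, rt to 50 °C
Reagents that add atoms: water, O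
Why: Known DDQ oxidation of pterocarpans to coumestans: hydride loss from the α-oxygenated benzylic C4–H and proton loss from C3 give benzofuran 16, a second hydride loss from the OCH2 group at C2 gives an aromatic benzopyrylium ion that water traps as lactol 17, and a third equivalent oxidises the lactol to the lactone. Each C–H bond attacked has an α-oxygen and leads to an aromatic product or cation, so it should react at a lower temperature than the CH2 of ring E, which has no α-oxygen.

Step 9
Reactants: 18 the coumestan acetate
Product: 19 the target, 4'-hydroxy-7-methoxycoumestan with ring E on C5–C6 (CNP0304440.0)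
Conditions: HCl (1.25 M in MeOH), THF, 50 °C
Reagents that add atoms: none
Why: Acid-catalysed transesterification of the aryl acetate with methanol. The lactone, the methyl ether and the ring-E ether are stable to these conditions, and the acid medium avoids the base-induced lactone opening.

## Compound list

1 | 2,6-dihydroxy-4-methoxyacetophenone | CC(=O)c1c(O)cc(OC)cc1O | starting material
2 | 3-methylbut-2-enal (prenal) | CC(C)=CC=O | starting material
3 | (6Z)-2-acetyl-3-hydroxy-5-methoxy-6-(3-methylbut-2-en-1-ylidene)cyclohexa-2,4-dien-1-one (ortho-quinone methide, not isolated) | CC(C)=C/C=C1\C(=O)C(C(C)=O)=C(O)C=C1OC | intermediate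
4 | 1-(7-hydroxy-5-methoxy-2,2-dimethyl-2H-chromen-8-yl)ethanone | CC(=O)c1c(O)cc(OC)c2C=CC(C)(C)Oc12 | intermediate
5 | 1-(7-hydroxy-5-methoxy-2,2-dimethylchroman-8-yl)ethanone | CC(=O)c1c(O)cc(OC)c2CCC(C)(C)Oc12 | intermediate
6 | 2,4-bis(benzyloxy)benzaldehyde | O=Cc1ccc(OCc2ccccc2)cc1OCc1ccccc1 | starting material
7 | 3-[2,4-bis(benzyloxy)phenyl]-3-hydroxy-1-(7-hydroxy-5-methoxy-2,2-dimethylchroman-8-yl)propan-1-one (racemic aldol adduct, not isolated) | COc1cc(O)c(C(=O)CC(O)c3ccc(OCc4ccccc4)cc3OCc3ccccc3)c2c1CCC(C)(C)O2 | intermediate
8 | (E)-3-[2,4-bis(benzyloxy)phenyl]-1-(7-hydroxy-5-methoxy-2,2-dimethylchroman-8-yl)prop-2-en-1-one | COc1cc(O)c(C(=O)/C=C/c3ccc(OCc4ccccc4)cc3OCc3ccccc3)c2c1CCC(C)(C)O2 | intermediate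
9 | 2-[2,4-bis(benzyloxy)phenyl]-1-(7-hydroxy-5-methoxy-2,2-dimethylchroman-8-yl)-3,3-dimethoxypropan-1-one (racemic, not isolated) | COc1cc(O)c(C(=O)C(C(OC)OC)c3ccc(OCc4ccccc4)cc3OCc3ccccc3)c2c1CCC(C)(C)O2 | intermediate
10 | 3-[2,4-bis(benzyloxy)phenyl]-7-methoxy-4H-chromen-4-one with the 2,2-dimethyl-3,4-dihydro-2H-pyran ring E fused at C5–C6, oxygen on C5 | COc1cc2occ(-c3ccc(OCc4ccccc4)cc3OCc3ccccc3)c(=O)c2c2c1CCC(C)(C)O2 | intermediate
11 | 3-(2,4-dihydroxyphenyl)-7-methoxy-4H-chromen-4-one with ring E fused at C5–C6, oxygen on C5 | COc1cc2occ(-c3ccc(O)cc3O)c(=O)c2c2c1CCC(C)(C)O2 | intermediate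
12 | 3-(2,4-dihydroxyphenyl)-7-methoxychroman-4-one with ring E fused at C5–C6, oxygen on C5 (racemic isoflavanone, not isolated) | COc1cc2OCC(c3ccc(O)cc3O)C(=O)c2c2c1CCC(C)(C)O2 | intermediate
13 | 3-(2,4-dihydroxyphenyl)-7-methoxychroman-4-ol with ring E fused at C5–C6, oxygen on C5 (racemic, cis and trans isomers, not isolated) | COc1cc2OCC(c3ccc(O)cc3O)C(O)c2c2c1CCC(C)(C)O2 | intermediate
14 | cis-pterocarpan phenol: 6a,11a-dihydro-6H-benzofuro[3,2-c]chromene with the C2' oxygen on C4, H-3 and H-4 cis, 4'-hydroxy, 7-methoxy, ring E on C5–C6 (racemic, one enantiomer drawn) | COc1cc2OC[C@@H]3c4ccc(O)cc4O[C@@H]3c2c2c1CCC(C)(C)O2 | intermediate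
15 | 4'-O-acetate of cis-pterocarpan 14 (racemic, one enantiomer drawn) | COc1cc2OC[C@@H]3c4ccc(OC(C)=O)cc4O[C@@H]3c2c2c1CCC(C)(C)O2 | intermediate
16 | pterocarpene acetate: 6H-benzofuro[3,2-c]chromene with C2 as OCH2, C3=C4 inside the benzofuran, 4'-acetoxy, 7-methoxy, ring E on C5–C6 (not isolated) | COc1cc2OCc3c4ccc(OC(C)=O)cc4oc3c2c2c1CCC(C)(C)O2 | intermediate
17 | lactol: compound 16 with a hydroxyl on C2 (racemic, not isolated) | COc1cc2OC(O)c3c4ccc(OC(C)=O)cc4oc3c2c2c1CCC(C)(C)O2 | intermediate
18 | coumestan acetate: 4'-acetoxy-7-methoxy-6H-benzofuro[3,2-c]chromen-6-one with ring E on C5–C6 | COc1cc2oc(=O)c3c4ccc(OC(C)=O)cc4oc3c2c2c1CCC(C)(C)O2 | intermediate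
19 | CNP0304440.0: 4'-hydroxy-7-methoxy-6H-benzofuro[3,2-c]chromen-6-one with the 2,2-dimethyl-3,4-dihydro-2H-pyran ring E on C5–C6, oxygen on C5 | COc1cc2oc(=O)c3c4ccc(O)cc4oc3c2c2c1CCC(C)(C)O2 | target

## Step count and uncertain steps

Total: 9 steps. Longest linear sequence: 9 steps (1 to 19); aldehyde 6 enters at step 3.

Step 4 (key step). The most likely failure is oxidation of the free-phenolic, oxygen-rich ring A by the thallium salt, or closure of the phenol on the β-carbon before the aryl group has moved, so that aurone- or flavanone-type material forms instead of acetal 9. The fallback avoids the oxidant and makes the C3–aryl bond by cross-coupling. It sets out from ketone 5. Heating 5 with dimethylformamide dimethyl acetal should give (E)-3-(dimethylamino)-1-(7-hydroxy-5-methoxy-2,2-dimethylchroman-8-yl)prop-2-en-1-one F1. Iodine in chloroform should iodinate the α-carbon, close the phenol onto the iminium carbon and expel dimethylamine to give the 3-iodo-7-methoxychromen-4-one with ring E on C5–C6 F2. Suzuki–Miyaura coupling of F2 with 2,4-bis(benzyloxy)phenylboronic acid (OB(O)c1ccc(OCc2ccccc2)cc1OCc1ccccc1), Pd(PPh3)4 (zerovalent palladium) and aqueous Na2CO3 in DME at 80 °C returns to the route at isoflavone 10.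

Step 8. Hydride abstraction may not stay at the α-oxygenated positions: the benzylic CH2 of ring E is attached to an oxygen-rich ring and can be dehydrogenated to the chromene, and the oxidation may also stall at the pterocarpene or lactol stage. The fallback stops relying on chemoselectivity. From 15, an excess of DDQ in wet dioxane at reflux drives the core fully to the lactone and lets ring E dehydrogenate, giving the coumestan acetate with a C=C bond in ring E F3, alone or mixed with 18. Hydrogenation of this material (H2, 10% Pd/C, EtOAc) should saturate only the ring-E alkene, since every other C=C bond is aromatic, and returns to the route at 18.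

Step 6. The diphenoxide of 11 may be a poor hydride acceptor, so the reduction may stop at the isoflavanone. On acidification the strongly stabilised C4 cation may lose a proton to give the isoflav-3-ene or be captured by solvent or by another molecule instead of by the C2' hydroxyl. The fallback replaces ionisation by activation of the alcohol. The reduction is quenched with aqueous NH4Cl, isoflavan-4-ol 13 is isolated, and the dihydrofuran is closed by Mitsunobu dehydration (PPh3, diisopropyl azodicarboxylate, THF, 0 °C). It sets out from 13, returns at 14 and makes no new compound (F0).

Step 1. Both hydroxyls of 1 are hydrogen-bonded to the ketone and the ring is deactivated by the acyl group, so the condensation may be slow, and forcing it may bring a second annulation on the remaining hydroxyl. The fallback builds the saturated ring directly by Friedel–Crafts chemistry. From 1, 2-methylbut-3-en-2-ol and BF3·OEt2 in dioxane should prenylate the ring carbon between hydroxyl and methoxy to give 1-[2,6-dihydroxy-4-methoxy-3-(3-methylbut-2-en-1-yl)phenyl]ethanone F4, which under the same acid closes by Markovnikov addition of the neighbouring hydroxyl to the alkene. The route is rejoined at chroman 5 and step 2 is skipped.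

## Further compounds

F1 | step 4 | (E)-3-(dimethylamino)-1-(7-hydroxy-5-methoxy-2,2-dimethylchroman-8-yl)prop-2-en-1-one | COc1cc(O)c(C(=O)/C=C/N(C)C)c2c1CCC(C)(C)O2
F2 | step 4 | 3-iodo-7-methoxy-4H-chromen-4-one with ring E fused at C5–C6, oxygen on C5 | COc1cc2occ(I)c(=O)c2c2c1CCC(C)(C)O2
F3 | step 8 | coumestan acetate with a 2,2-dimethyl-2H-pyran (chromene) ring E | COc1cc2oc(=O)c3c4ccc(OC(C)=O)cc4oc3c2c2c1C=CC(C)(C)O2
F0 | step 6 | none | none
F4 | step 1 | 1-[2,6-dihydroxy-4-methoxy-3-(3-methylbut-2-en-1-yl)phenyl]ethanone | CC(=O)c1c(O)cc(OC)c(CC=C(C)C)c1O
A1 | alternative 1 | target skeleton with ring D as a cyclohexanone, ketone at C4' | COc1cc2oc(=O)c3c4CCC(=O)Cc4oc3c2c2c1CCC(C)(C)O2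
A2 | alternative 1 | 4-hydroxy-7-methoxycoumarin with ring E fused at C5–C6, oxygen on C5 | COc1cc2oc(=O)cc(O)c2c2c1CCC(C)(C)O2
A3 | alternative 1 | 6-bromo-3-ethoxycyclohex-2-en-1-one (racemic) | CCOC1=CC(=O)C(Br)CC1
A4 | alternative 2 | 3-(4-benzyloxy-2-hydroxyphenyl)-4,5,7-trihydroxycoumarin | Oc1cc(O)c2c(O)c(-c3ccc(OCc4ccccc4)cc3O)c(=O)oc2c1
A5 | alternative 2 | phloroglucinol | Oc1cc(O)cc(O)c1
A6 | alternative 2 | ethyl 6-benzyloxy-2-oxo-2,3-dihydrobenzofuran-3-carboxylate (racemic) | CCOC(=O)C1C(=O)Oc2cc(OCc3ccccc3)ccc21
A7 | alternative 3 | 4'-O-benzyl ether of the target | COc1cc2oc(=O)c3c4ccc(OCc5ccccc5)cc4oc3c2c2c1CCC(C)(C)O2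
A8 | alternative 3 | 5-(benzyloxy)-2-[(7-hydroxy-5-methoxy-2,2-dimethylchroman-8-yl)ethynyl]phenol | COc1cc(O)c(C#Cc3ccc(OCc4ccccc4)cc3O)c2c1CCC(C)(C)O2
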